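Compound numbers refer to the compound list after the steps; TBS = tert-butyldimethylsilyl.

## Analysis of the target

The target 18 is a cis-fused tetrahydrofuro[3,4-c]furan-1-one: a γ-lactone (C1, O2, C3, C3a, C6a) and a tetrahydrofuran (C3a, C4, O5, C6, C6a) share the C3a–C6a bond. It has four contiguous stereocentres, C3 (S), C3a (R), C6a (S) and C6 (S); H3a and H6a are cis and both aryl groups sit on the convex face, so H3 is trans to H3a and H6 is trans to H6a. The two benzylic carbons carry different rings, a 4-hydroxy-3-methoxyphenyl group on the lactone carbon C3 and a catechol on the ether carbon C6, so no symmetry can be used and each aryl group must be introduced separately with fixed regiochemistry. Sensitive features are the oxidisable catechol, the two para-hydroxybenzylic C–O bonds (C3–O2 and C6–O5), which ionise in acid, open to quinone methides in base and are at risk under hydrogenolysis, and the lactone α-carbon C6a, whose enolate has O5 in the β-position. The hard part is fixing C3 and C6 relative to the ring fusion: in dioxabicyclo[3.3.0]octanes exo and endo benzylic aryl groups differ little in energy, so equilibration cannot be trusted and both centres are better set under kinetic control. The plan rests on the substitution pattern of the tetrahydrofuran ring: aryl on C6, a carboxyl carbon (C1) on C6a, one carbon (C3) on C3a and an unsubstituted C4. This is the sum of a three-atom O5–C4–C3a unit whose C3a is an allylic terminus (its vinyl group being the later C3) and a C6=C6a acceptor carrying the aryl group and the carboxyl carbon.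

## Retrosynthetic reasoning

18 ⇒ 17. The three phenols stay masked as TBS ethers to the end. The last step cuts only O–Si bonds under buffered conditions that touch neither benzylic C–O bond. Benzyl ethers were not chosen because their hydrogenolysis would endanger C3–O2 and C6–O5.

17 ⇒ 16. A methoxycarbonyl group is added back on C6a. This makes C6a a malonate carbon, which activates the acceptor of the key step, removes any stereochemical question at C6a until the end, and guarantees one ester cis to C3. The forward step removes the ester and protonates C6a; the cis ring fusion allows only one outcome.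

16 ⇒ 14. The lactone bond C1–O2 and the C3–H bond are cut, leading to aryl ketone 14. C3 is thus created by hydride addition, not aryl addition. With C6a as the large substituent on C3a, the Felkin–Anh arrangement sends a hydride to the face that leaves the aryl group on the convex side. An aryl nucleophile adding to aldehyde 7 under the same model would give the C3 epimer, and thermodynamic correction afterwards would be unreliable. The resulting C3 hydroxyl is γ to the cis ester and closes the lactone.

14 ⇒ 8 + 10. The C3–aryl bond is cut between an acyl donor and an aryl metal. The bromine of 10 fixes attachment para to the silyloxy group, which electrophilic substitution of a guaiacol ring would not do cleanly. 10 comes from 9 by silylation.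

8 ⇒ 7 ⇒ 6. The carboxyl carbon C3 is traced back to a vinyl group on C3a: oxidative cleavage of the C=C bond gives aldehyde 7, and oxidation gives acid 8. The vinyl group is the only form of C3 the key step can deliver, and neither oxidation touches a stereocentre.

6 ⇒ 4 + 5 (key disconnection). O5–C6 and C6a–C3a are cut. This is the only pair of ring bonds whose cleavage gives two simple, stable partners: arylidene malonate 4 (C6, C6a) and racemic 5 (O5, C4, C3a and the vinyl carbon that becomes C3). One ring, two skeletal bonds and the stereocentres C3a and C6 are gained in one catalytic step. The forward reaction must convert racemic 5 into one configuration at C3a, close the ring at the internal allyl terminus, and place aryl and vinyl trans.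

4 ⇒ 2 + 3, 2 ⇒ 1. The C6=C6a bond comes from a Knoevenagel condensation of 3 with 2, and 2 from 1 by silylation. The key-step precursor is thus reached in two routine steps.

## Alternatives that were turned down

Alternative 1: Both aryl–carbon bonds (C6–aryl, C3–aryl) are cut, leaving the complete cis-fused bicycle with acetal carbons at both ends, 6-acetoxy-3-menthyloxytetrahydrofuro[3,4-c]furan-1-one A2. In the forward key step BF3·OEt2 ionises the C6 acetate and 1,2-bis(allyloxy)benzene A3 attacks the oxocarbenium ion. TiCl4 then ionises the C3 menthyloxy acylal and guaiacol A4 attacks para to its hydroxyl group, giving the bis(allyl) ether A1 of the target; no ring is closed.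
- For: both aryl groups arrive late from simple arenes, and attack on the convex face of a cis-fused oxocarbenium ion is a sound kinetic way to place each aryl group exo. On this point it is stronger than the chosen plan, which must earn C6 in a catalytic step and C3 in a separate reduction.
- Against: the second ionisation is at an acylal carbon whose cation is destabilised by the lactone carbonyl. It needs a strong Lewis acid while the new electron-rich benzylic ether at C6 and two allyl ethers are present, so re-ionisation at C6 and allyl migration compete. A4 can also react ortho to the hydroxyl or on oxygen. The differentiated core A2 is itself a multi-step problem with all ring construction still to do.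
- Comparison: the chosen plan builds the ring and two stereocentres from simple components in one step and fixes aryl regiochemistry through the starting materials.

Alternative 2: The bonds C3a–C6a and C1–O2 are cut with ring expansion. C1 becomes a ketone between C3a and C6a in a six-membered ring, the 3-diazotetrahydropyran-4-one A6, which already carries the catechol on C6 and the aryl(hydroxy)methyl group on C3a. Irradiation expels N2, C3a migrates from C1 to C6a with retention (contracting the pyranone to the tetrahydrofuran), and the C3 hydroxyl adds to the ketene to close the lactone. The product is the tris-silyl ether A5, the same substance as 17.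
- For: the lactone forms without reagents, the intramolecular ketene capture can only give the cis fusion, and no ester has to be removed afterwards. It therefore avoids the one harsh step of the chosen plan (step 9), and here it is stronger.
- Against: the step creates no stereocentre other than C6a, so C6, C3a and C3 must all be set while building a trisubstituted tetrahydropyranone, which is longer than the whole chosen sequence. The carbene at C6a has a benzylic C6–H beside it and a free hydroxyl five atoms away, so 1,2-hydrogen shift and O–H insertion compete with the Wolff shift.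
- Comparison: the chosen plan sets two of the four centres while building the ring and needs no preformed heterocycle.

Alternative 3: The bonds C3–C3a and C6a–C6 are cut on a lactone template, (5R)-5-menthyloxy-2(5H)-furanone A8, whose carbonyl carbon is C1 and whose acetal carbon is C4. In one flask 2-lithio-2-[4-(tert-butyldimethylsilyloxy)-3-methoxyphenyl]-1,3-dithiane A9 adds to C3a anti to the menthyloxy group. The lactone enolate at C6a then adds to 3,4-bis(tert-butyldimethylsilyloxy)benzaldehyde A10 (the same substance as 2), giving the trans,trans lactone A7; no ring of the target is closed.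
- For: the conjugate addition–aldol sequence is highly dependable, the auxiliary fixes C3a and C6a in absolute terms without a catalyst, and both aryl groups come from defined reagents. For C3a and C6a it is more certain than the palladium step chosen here.
- Against: the lactone of A7 is the wrong one (C1 is esterified to the C4 acetal oxygen, not to C3). The dithiane must be removed in the presence of three electron-rich silyloxyarenes, the C3 ketone reduced selectively, the C4 acetal reduced and closed onto C6, and the lactone transposed to O2. The aldol gives little control at C6 and the auxiliary is stoichiometric.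
- Comparison: the chosen plan closes the tetrahydrofuran in the same step that forms its C–C bond, has C1 and C4 at the correct oxidation level from the start, and uses chirality catalytically.

Key step: step 3

Assumption: the (1R,2R) enantiomer of the diphosphine L* is taken to give the (4R) centre of 6; if the sense of induction proves opposite, the (1S,2S) ligand is used and nothing else changes.

## Route

Step 1
Reactants: 1 protocatechualdehyde (3,4-dihydroxybenzaldehyde)
Product: 2 bis-silyl aldehyde (3,4-bis(tert-butyldimethylsilyloxy)benzaldehyde)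
Conditions: TBSCl, imidazole, DMF, rt
Reagents that add atoms: tert-butyldimethylsilyl chloride, CC(C)(C)[Si](C)(C)Cl
Why: Imidazole-promoted silylation of both phenols; the aldehyde is untouched, and the aryl silyl ethers are expected to withstand the amine, palladium, oxidant, organometallic and hydride steps that follow.

Step 2
Reactants: 2 bis-silyl aldehyde; 3 dimethyl malonate
Product: 4 arylidene malonate (dimethyl 2-[3,4-bis(tert-butyldimethylsilyloxy)benzylidene]malonate)
Conditions: piperidine (cat.), AcOH (cat.), toluene, reflux, Dean–Stark
Reagents that add atoms: none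
Why: Knoevenagel condensation driven by azeotropic removal of water; the two esters are identical, so the alkene has no geometry to control.

Step 3
Reactants: 4 arylidene malonate; 5 racemic 2-vinyloxirane
Product: 6 vinyl tetrahydrofuran (dimethyl (2R,4R)-2-[3,4-bis(tert-butyldimethylsilyloxy)phenyl]-4-vinyltetrahydrofuran-3,3-dicarboxylate; aryl and vinyl trans)
Conditions: 5 (2 equiv, slow addition), Pd2(dba)3·CHCl3 (2.5 mol%), (1R,2R)-L* (7.5 mol%), THF, 0 °C to rt; L* = N,N′-[(1R,2R)-cyclohexane-1,2-diyl]bis[2-(diphenylphosphanyl)-1-naphthamide]
Reagents that add atoms: none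
Why: Zerovalent palladium ionises racemic 5 to a zwitterionic π-allylpalladium alkoxide, and the two diastereomeric complexes formed with the chiral diphosphine interconvert by π–σ–π isomerisation through the unsubstituted allyl terminus. The alkoxide O5 adds reversibly to C6 of 4 (oxa-Michael), and the malonate carbanion C6a then attacks the internal allyl terminus C3a anti to palladium, releasing the catalyst. The closest known reaction type is the palladium-catalysed (3+2) cycloaddition of vinyl epoxides or vinylethylene carbonates with doubly activated alkenes, including variants with chiral ligands. The tetrahydrofuran closes by a 5-exo attack on the π-allyl unit; the tether from O5 allows the carbanion to reach only the proximal terminus through a five-membered transition state, the distal one requiring a seven-membered ring. C3a is set by the ligand in a dynamic kinetic asymmetric transformation, because ring closure is the first irreversible event. C6 is set in the same transition state: the open oxa-Michael adducts equilibrate, and the closure that puts the aryl group and the palladium-bound vinyl fragment on opposite faces of the forming ring is expected to win, giving the 2,4-trans ring. C6a needs no control because its two esters are identical, and one of them is necessarily cis to the vinyl group. The step also needs capture of the zwitterion by 4 to outrun its oligomerisation, which slow addition of 5 to an excess of acceptor is meant to secure.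

Step 4
Reactants: 6 vinyl tetrahydrofuran
Product: 7 aldehyde (dimethyl (2R,4R)-2-[3,4-bis(tert-butyldimethylsilyloxy)phenyl]-4-formyltetrahydrofuran-3,3-dicarboxylate)
Conditions: O3, CH2Cl2, −78 °C (Sudan Red 7B as end-point indicator); PPh3, −78 °C to rt
Reagents that add atoms: ozone, [O-][O+]=O
Why: Ozonolysis of the monosubstituted alkene, which reacts far faster with ozone than the silylated arene; reduction of the ozonide with PPh3 is neutral and spares the base-sensitive β-alkoxy aldehyde and the C3a centre.

Step 5
Reactants: 7 aldehyde
Product: 8 acid ((3R,5R)-5-[3,4-bis(tert-butyldimethylsilyloxy)phenyl]-4,4-bis(methoxycarbonyl)tetrahydrofuran-3-carboxylic acid)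
Conditions: NaClO2, NaH2PO4, 2-methyl-2-butene, t-BuOH/H2O, 0 °C to rt
Reagents that add atoms: sodium chlorite, [Na+].[O-]Cl=O
Why: Pinnick oxidation at buffered pH with an alkene as hypochlorite scavenger; the conditions are non-basic, so C3a, the silyl ethers and the esters are left alone.

Step 6
Reactants: 9 bromoguaiacol (4-bromo-2-methoxyphenol)
Product: 10 aryl bromide ((4-bromo-2-methoxyphenoxy)(tert-butyl)dimethylsilane)
Conditions: TBSCl, imidazole, DMF, rt
Reagents that add atoms: tert-butyldimethylsilyl chloride, CC(C)(C)[Si](C)(C)Cl
Why: Routine phenol silylation, which makes the bromide fit for halogen–lithium exchange in step 7.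

Step 7
Reactants: 8 acid; 10 aryl bromide
Product: 14 aryl ketone (dimethyl (2R,4R)-2-[3,4-bis(tert-butyldimethylsilyloxy)phenyl]-4-[4-(tert-butyldimethylsilyloxy)-3-methoxybenzoyl]tetrahydrofuran-3,3-dicarboxylate), via acid chloride 11 (not isolated), via aryllithium 12 (not isolated), via arylzinc chloride 13 (not isolated)
Conditions: 8, (COCl)2, DMF (cat.), CH2Cl2, 0 °C to rt, evaporate; 10, n-BuLi, THF, −78 °C, then ZnCl2, −78 to 0 °C; combine, Pd(PPh3)4 (5 mol%), THF, 0 °C to rt
Reagents that add atoms: none
Why: Negishi acylation: the acid chloride adds oxidatively to zerovalent palladium and the arylzinc chloride, made by bromine–lithium exchange and transmetalation, delivers the aryl group. The weakly basic organozinc tolerates the methyl esters and should not enolise C3a.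

Step 8
Reactants: 14 aryl ketone
Product: 16 lactone ester (methyl (3S,3aR,6R,6aS)-6-[3,4-bis(tert-butyldimethylsilyloxy)phenyl]-3-[4-(tert-butyldimethylsilyloxy)-3-methoxyphenyl]-1-oxotetrahydro-1H,3H-furo[3,4-c]furan-6a-carboxylate; cis-fused with both aryl groups on the convex face), via hydroxy diester 15 (not isolated)
Conditions: LiBH(s-Bu)3, THF, −78 °C; AcOH, −78 °C to rt; PPTS (cat.), toluene, 50 °C
Reagents that add atoms: none
Why: Felkin–Anh-controlled reduction: with the quaternary C6a anti to the incoming hydride and the aryl group gauche to H3a, the bulky non-chelating hydride should give the (S)-configured C3 carbinol. After a cold acidic quench, this hydroxyl attacks the ester cis to it on C6a and closes the cis-fused γ-lactone with loss of methanol, which also fixes C6a.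

Step 9
Reactants: 16 lactone ester
Product: 17 tris-silyl lactone ((3S,3aR,6S,6aS)-6-[3,4-bis(tert-butyldimethylsilyloxy)phenyl]-3-[4-(tert-butyldimethylsilyloxy)-3-methoxyphenyl]tetrahydro-1H,3H-furo[3,4-c]furan-1-one)
Conditions: LiCl, H2O, DMSO, 130 °C
Reagents that add atoms: none
Why: Krapcho demethoxycarbonylation: chloride demethylates the doubly activated ester, the carboxylate loses CO2 and the lactone enolate is protonated to the only unstrained, cis-fused ring junction, so H6a ends on the convex face. Any aryl silyl ether lost here does not matter, because step 10 removes them all.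

Step 10
Reactants: 17 tris-silyl lactone
Product: 18 target ((3S,3aR,6S,6aS)-6-(3,4-dihydroxyphenyl)-3-(4-hydroxy-3-methoxyphenyl)tetrahydro-1H,3H-furo[3,4-c]furan-1-one)
Conditions: TBAF, AcOH, THF, 0 °C to rt
Reagents that add atoms: none
Why: Fluoride cleaves the three aryl silyl ethers; buffering with acetic acid keeps the phenols protonated, so neither quinone methide formation at C3 or C6 nor catechol oxidation should set in.

## Compound list

1 | 3,4-dihydroxybenzaldehyde | O=Cc1ccc(O)c(O)c1 | starting material
2 | 3,4-bis(tert-butyldimethylsilyloxy)benzaldehyde | O=Cc1ccc(O[Si](C)(C)C(C)(C)C)c(O[Si](C)(C)C(C)(C)C)c1 | intermediate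
3 | dimethyl malonate | COC(=O)CC(=O)OC | starting material
4 | dimethyl 2-[3,4-bis(tert-butyldimethylsilyloxy)benzylidene]malonate | COC(=O)C(=Cc1ccc(O[Si](C)(C)C(C)(C)C)c(O[Si](C)(C)C(C)(C)C)c1)C(=O)OC | intermediate
5 | 2-vinyloxirane (racemic) | C=CC1CO1 | starting material
6 | dimethyl (2R,4R)-2-[3,4-bis(tert-butyldimethylsilyloxy)phenyl]-4-vinyltetrahydrofuran-3,3-dicarboxylate | COC(=O)C1(C(=O)OC)[C@@H](C=C)CO[C@@H]1c1ccc(O[Si](C)(C)C(C)(C)C)c(O[Si](C)(C)C(C)(C)C)c1 | intermediate
7 | dimethyl (2R,4R)-2-[3,4-bis(tert-butyldimethylsilyloxy)phenyl]-4-formyltetrahydrofuran-3,3-dicarboxylate | COC(=O)C1(C(=O)OC)[C@@H](C=O)CO[C@@H]1c1ccc(O[Si](C)(C)C(C)(C)C)c(O[Si](C)(C)C(C)(C)C)c1 | intermediate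
8 | (3R,5R)-5-[3,4-bis(tert-butyldimethylsilyloxy)phenyl]-4,4-bis(methoxycarbonyl)tetrahydrofuran-3-carboxylic acid | COC(=O)C1(C(=O)OC)[C@@H](C(=O)O)CO[C@@H]1c1ccc(O[Si](C)(C)C(C)(C)C)c(O[Si](C)(C)C(C)(C)C)c1 | intermediate
9 | 4-bromo-2-methoxyphenol | COc1cc(Br)ccc1O | starting material
10 | (4-bromo-2-methoxyphenoxy)(tert-butyl)dimethylsilane | COc1cc(Br)ccc1O[Si](C)(C)C(C)(C)C | intermediate
11 | dimethyl (2R,4R)-2-[3,4-bis(tert-butyldimethylsilyloxy)phenyl]-4-(chlorocarbonyl)tetrahydrofuran-3,3-dicarboxylate (not isolated) | COC(=O)C1(C(=O)OC)[C@@H](C(Cl)=O)CO[C@@H]1c1ccc(O[Si](C)(C)C(C)(C)C)c(O[Si](C)(C)C(C)(C)C)c1 | intermediate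
12 | [4-(tert-butyldimethylsilyloxy)-3-methoxyphenyl]lithium (not isolated) | COc1cc([Li])ccc1O[Si](C)(C)C(C)(C)C | intermediate
13 | [4-(tert-butyldimethylsilyloxy)-3-methoxyphenyl]zinc chloride (not isolated) | COc1cc([Zn]Cl)ccc1O[Si](C)(C)C(C)(C)C | intermediate
14 | dimethyl (2R,4R)-2-[3,4-bis(tert-butyldimethylsilyloxy)phenyl]-4-[4-(tert-butyldimethylsilyloxy)-3-methoxybenzoyl]tetrahydrofuran-3,3-dicarboxylate | COC(=O)C1(C(=O)OC)[C@@H](C(=O)c2ccc(O[Si](C)(C)C(C)(C)C)c(OC)c2)CO[C@@H]1c1ccc(O[Si](C)(C)C(C)(C)C)c(O[Si](C)(C)C(C)(C)C)c1 | intermediate
15 | dimethyl (2R,4R)-2-[3,4-bis(tert-butyldimethylsilyloxy)phenyl]-4-{(S)-[4-(tert-butyldimethylsilyloxy)-3-methoxyphenyl](hydroxy)methyl}tetrahydrofuran-3,3-dicarboxylate (not isolated) | COC(=O)C1(C(=O)OC)[C@@H]([C@H](O)c2ccc(O[Si](C)(C)C(C)(C)C)c(OC)c2)CO[C@@H]1c1ccc(O[Si](C)(C)C(C)(C)C)c(O[Si](C)(C)C(C)(C)C)c1 | intermediate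
16 | methyl (3S,3aR,6R,6aS)-6-[3,4-bis(tert-butyldimethylsilyloxy)phenyl]-3-[4-(tert-butyldimethylsilyloxy)-3-methoxyphenyl]-1-oxotetrahydro-1H,3H-furo[3,4-c]furan-6a-carboxylate | COc1cc([C@H]2OC(=O)[C@@]3(C(=O)OC)[C@@H]2CO[C@@H]3c2ccc(O[Si](C)(C)C(C)(C)C)c(O[Si](C)(C)C(C)(C)C)c2)ccc1O[Si](C)(C)C(C)(C)C | intermediate
17 | (3S,3aR,6S,6aS)-6-[3,4-bis(tert-butyldimethylsilyloxy)phenyl]-3-[4-(tert-butyldimethylsilyloxy)-3-methoxyphenyl]tetrahydro-1H,3H-furo[3,4-c]furan-1-one | COc1cc([C@H]2OC(=O)[C@H]3[C@@H]2CO[C@@H]3c2ccc(O[Si](C)(C)C(C)(C)C)c(O[Si](C)(C)C(C)(C)C)c2)ccc1O[Si](C)(C)C(C)(C)C | intermediate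
18 | (3S,3aR,6S,6aS)-6-(3,4-dihydroxyphenyl)-3-(4-hydroxy-3-methoxyphenyl)tetrahydro-1H,3H-furo[3,4-c]furan-1-one | COc1cc([C@H]2OC(=O)[C@H]3[C@@H]2CO[C@@H]3c2ccc(O)c(O)c2)ccc1O | target

## Step count and least certain steps

Total: 10 steps. Longest linear sequence: 9 steps (steps 1–5 and 7–10); step 6 is a one-step side branch.

Step 3 (key step). The most likely failure is insufficient stereocontrol. Ring closure may not be slow enough relative to equilibration of the diastereomeric π-allyl complexes, or the ligand may not discriminate the two C6 epimers of the open adduct, so that enantiomeric purity at C3a or the 2,4-trans preference falls short. The electron-rich arylidene malonate is also a weak oxa-Michael acceptor, so oligomerisation of the epoxide and silyl transfer from an aryl silyl ether to the alkoxide can compete. The fallback replaces asymmetric catalysis by resolution. It sets out from 4 and 5, which are combined under Pd(PPh3)4 in THF to the racemic trans tetrahydrofuran, that is 6 together with its mirror image dimethyl (2S,4S)-2-[3,4-bis(tert-butyldimethylsilyloxy)phenyl]-4-vinyltetrahydrofuran-3,3-dicarboxylate F1; any cis isomer is removed by chromatography. The conditions of steps 4 and 5 then give 7 with its mirror image, the (2S,4S) aldehyde F2, and 8 with its mirror image, the (3S,5S) acid F3. The racemic acid is crystallised with 1-phenylethylamine as the less soluble diastereomeric salt, the 1-phenylethylammonium salt of 8 F4 (the amine enantiomer to be chosen by trial), while F3 stays in the mother liquor. Aqueous HCl liberates 8, where the route is rejoined.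

Step 8. The most likely failure is poor facial selectivity of hydride delivery, if lithium chelation between the ketone and an ester carbonyl overrides the Felkin–Anh arrangement. Enolisation towards C3a, eroding that centre, is a second risk. The fallback uses thermodynamic instead of kinetic control and sets out from 14. Reduction with NaBH4/CeCl3·7H2O in MeOH at −78 °C is accepted as unselective and gives 15 together with its carbinol epimer, the (R)-hydroxy diester F5. Both lactonise under the PPTS conditions, giving 16 and its C3 epimer, the (3R,3aR,6R,6aS) lactone ester F6. The mixture is treated with BF3·OEt2 in CH2Cl2 at low temperature, which ionises the benzylic C3–O2 bond (a malonate-type carboxylate leaves) and lets it reclose to the less crowded convex-face aryl isomer 16. C6 cannot ionise at this stage because its cation would sit next to the doubly acylated C6a. Recovered F6 is resubmitted, and the route continues from 16.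

Step 9. The most likely failures are loss of aryl silyl ethers under hot halide and water, opening of the tetrahydrofuran by expulsion of O5 from the transient C6a enolate, and chloride attack at the benzylic C3. The fallback replaces halide dealkylation by ester hydrolysis and thermal decarboxylation and sets out from 16. Me3SnOH in 1,2-dichloroethane at 80 °C cleaves the methyl ester to the (3S,3aR,6R,6aS) lactone 6a-carboxylic acid F7. This acid loses CO2 on heating in toluene through the cyclic six-membered transition state without a free enolate, and the enol tautomerises to the cis-fused lactone 17, where the route is rejoined.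

Step 7. The most likely failure is slow oxidative addition or transmetalation at the hindered acyl chloride, with decarbonylation of the acylpalladium intermediate or loss of HCl across C3–C3a to a ketene as side processes. The fallback replaces cross-coupling by chelation-activated acyl substitution and sets out from 8. 2,2′-Dipyridyl disulfide and PPh3 convert 8 into the S-(pyridin-2-yl) thioester F8. The aryl Grignard reagent [4-(tert-butyldimethylsilyloxy)-3-methoxyphenyl]magnesium bromide F9, made from 10 and Mg in THF, is added at −78 °C and gives ketone 14, where the route is rejoined.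

## Further compounds

F1 | step 3 | dimethyl (2S,4S)-2-[3,4-bis(tert-butyldimethylsilyloxy)phenyl]-4-vinyltetrahydrofuran-3,3-dicarboxylate (mirror image of 6) | COC(=O)C1(C(=O)OC)[C@H](C=C)CO[C@H]1c1ccc(O[Si](C)(C)C(C)(C)C)c(O[Si](C)(C)C(C)(C)C)c1
F2 | step 3 | dimethyl (2S,4S)-2-[3,4-bis(tert-butyldimethylsilyloxy)phenyl]-4-formyltetrahydrofuran-3,3-dicarboxylate (mirror image of 7) | COC(=O)C1(C(=O)OC)[C@H](C=O)CO[C@H]1c1ccc(O[Si](C)(C)C(C)(C)C)c(O[Si](C)(C)C(C)(C)C)c1
F3 | step 3 | (3S,5S)-5-[3,4-bis(tert-butyldimethylsilyloxy)phenyl]-4,4-bis(methoxycarbonyl)tetrahydrofuran-3-carboxylic acid (mirror image of 8) | COC(=O)C1(C(=O)OC)[C@H](C(=O)O)CO[C@H]1c1ccc(O[Si](C)(C)C(C)(C)C)c(O[Si](C)(C)C(C)(C)C)c1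
F4 | step 3 | 1-phenylethylammonium (3R,5R)-5-[3,4-bis(tert-butyldimethylsilyloxy)phenyl]-4,4-bis(methoxycarbonyl)tetrahydrofuran-3-carboxylate (the structure does not show the hand of the amine) | COC(=O)C1(C(=O)OC)[C@@H](C(=O)[O-])CO[C@@H]1c1ccc(O[Si](C)(C)C(C)(C)C)c(O[Si](C)(C)C(C)(C)C)c1.CC([NH3+])c1ccccc1
F5 | step 8 | dimethyl (2R,4R)-2-[3,4-bis(tert-butyldimethylsilyloxy)phenyl]-4-{(R)-[4-(tert-butyldimethylsilyloxy)-3-methoxyphenyl](hydroxy)methyl}tetrahydrofuran-3,3-dicarboxylate | COC(=O)C1(C(=O)OC)[C@@H]([C@@H](O)c2ccc(O[Si](C)(C)C(C)(C)C)c(OC)c2)CO[C@@H]1c1ccc(O[Si](C)(C)C(C)(C)C)c(O[Si](C)(C)C(C)(C)C)c1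
F6 | step 8 | methyl (3R,3aR,6R,6aS)-6-[3,4-bis(tert-butyldimethylsilyloxy)phenyl]-3-[4-(tert-butyldimethylsilyloxy)-3-methoxyphenyl]-1-oxotetrahydro-1H,3H-furo[3,4-c]furan-6a-carboxylate | COc1cc([C@@H]2OC(=O)[C@@]3(C(=O)OC)[C@@H]2CO[C@@H]3c2ccc(O[Si](C)(C)C(C)(C)C)c(O[Si](C)(C)C(C)(C)C)c2)ccc1O[Si](C)(C)C(C)(C)C
F7 | step 9 | (3S,3aR,6R,6aS)-6-[3,4-bis(tert-butyldimethylsilyloxy)phenyl]-3-[4-(tert-butyldimethylsilyloxy)-3-methoxyphenyl]-1-oxotetrahydro-1H,3H-furo[3,4-c]furan-6a-carboxylic acid | COc1cc([C@H]2OC(=O)[C@@]3(C(=O)O)[C@@H]2CO[C@@H]3c2ccc(O[Si](C)(C)C(C)(C)C)c(O[Si](C)(C)C(C)(C)C)c2)ccc1O[Si](C)(C)C(C)(C)C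
F8 | step 7 | dimethyl (2R,4R)-2-[3,4-bis(tert-butyldimethylsilyloxy)phenyl]-4-[(pyridin-2-ylsulfanyl)carbonyl]tetrahydrofuran-3,3-dicarboxylate | COC(=O)C1(C(=O)OC)[C@@H](C(=O)Sc2ccccn2)CO[C@@H]1c1ccc(O[Si](C)(C)C(C)(C)C)c(O[Si](C)(C)C(C)(C)C)c1
F9 | step 7 | [4-(tert-butyldimethylsilyloxy)-3-methoxyphenyl]magnesium bromide | COc1cc([Mg]Br)ccc1O[Si](C)(C)C(C)(C)C
A1 | alternative 1 | (3S,3aR,6S,6aS)-6-[3,4-bis(allyloxy)phenyl]-3-(4-hydroxy-3-methoxyphenyl)tetrahydro-1H,3H-furo[3,4-c]furan-1-one | COc1cc([C@H]2OC(=O)[C@H]3[C@@H]2CO[C@@H]3c2ccc(OCC=C)c(OCC=C)c2)ccc1O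
A2 | alternative 1 | cis-fused 6-acetoxy-3-[(1R,2S,5R)-menthyloxy]tetrahydro-1H,3H-furo[3,4-c]furan-1-one (both acetal substituents drawn on the convex face) | CC(C)[C@@H]1CC[C@@H](C)C[C@H]1O[C@H]1OC(=O)[C@H]2[C@@H]1CO[C@@H]2OC(C)=O
A3 | alternative 1 | 1,2-bis(allyloxy)benzene | C=CCOc1ccccc1OCC=C
A4 | alternative 1 | guaiacol (2-methoxyphenol) | COc1ccccc1O
A5 | alternative 2 | (3S,3aR,6S,6aS)-6-[3,4-bis(tert-butyldimethylsilyloxy)phenyl]-3-[4-(tert-butyldimethylsilyloxy)-3-methoxyphenyl]tetrahydro-1H,3H-furo[3,4-c]furan-1-one | COc1cc([C@H]2OC(=O)[C@H]3[C@@H]2CO[C@@H]3c2ccc(O[Si](C)(C)C(C)(C)C)c(O[Si](C)(C)C(C)(C)C)c2)ccc1O[Si](C)(C)C(C)(C)C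
A6 | alternative 2 | 2-[3,4-bis(tert-butyldimethylsilyloxy)phenyl]-3-diazo-5-{[4-(tert-butyldimethylsilyloxy)-3-methoxyphenyl](hydroxy)methyl}tetrahydropyran-4-one (configured as required for A5) | COc1cc([C@@H](O)[C@H]2CO[C@H](c3ccc(O[Si](C)(C)C(C)(C)C)c(O[Si](C)(C)C(C)(C)C)c3)C(=[N+]=[N-])C2=O)ccc1O[Si](C)(C)C(C)(C)C
A7 | alternative 3 | trans,trans 3-[aryl(hydroxy)methyl]-4-(2-aryl-1,3-dithian-2-yl)-5-menthyloxybutyrolactone | O=C1O[C@@H](O[C@@H]2C[C@H](C)CC[C@H]2C(C)C)[C@H](C2(SCCCS2)c2ccc(O[Si](C)(C)C(C)(C)C)c(OC)c2)[C@H]1[C@H](O)c1ccc(O[Si](C)(C)C(C)(C)C)c(O[Si](C)(C)C(C)(C)C)c1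
A8 | alternative 3 | (5R)-5-[(1R,2S,5R)-menthyloxy]-2(5H)-furanone | O=C1O[C@@H](O[C@@H]2C[C@H](C)CC[C@H]2C(C)C)C=C1
A9 | alternative 3 | 2-lithio-2-[4-(tert-butyldimethylsilyloxy)-3-methoxyphenyl]-1,3-dithiane | COc1cc(C2([Li])SCCCS2)ccc1O[Si](C)(C)C(C)(C)C
A10 | alternative 3 | 3,4-bis(tert-butyldimethylsilyloxy)benzaldehyde | O=Cc1ccc(O[Si](C)(C)C(C)(C)C)c(O[Si](C)(C)C(C)(C)C)c1
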